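**Plan**

- Numbering: bicyclo[3.3.1]nonane with C1 = prenyl bridgehead next to C8(Me2), C5 = bridgehead carrying the C10 chain (C1′–C8′), C9 = bridging ketone; ring A = C1–C2–C3–C4–C5–C9, ring B = C1–C8–C7–C6–C5–C9.
- Retrosynthetic cuts, in order: silyl and methyl masks; C3–aroyl (vinyllithium + acid chloride); C5–C1′ (bridgehead carbanion + allylic bromide); then C1–C2 and C4–C5 together.
- Enabling feature: ring B is a cyclohexanone (C9=O) whose two α-carbons are C1 and C5, and C2–C3–C4 is a malonyl unit at the acid oxidation level. Ring A can therefore be laid across ring B by a double C-acylation (Effenberger annulation) of a silyl enol ether with malonyl dichloride.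
- Forward order: ring B by organocatalytic Michael/aldol, two cuprate additions (gem-dimethyl, C1 prenyl), annulation to ring A, O-methyl mask, C5 chain, C3 aroyl, unmasking.
- Stereochemistry: C7 from the diarylprolinol-ether Michael step; C1 and C5 relayed from C7 in the annulation; C4′ from a Keck allylation; 2′E from SeO2 oxidation of prenyl acetate.

Key step: step 7

Remark: 5-methylhex-4-enal (1) is taken as purchasable. O-Methylation of 14 is assumed to occur at the less hindered C4 oxygen. Ketone 9 is drawn as its diequatorial C2 epimer, although either epimer serves.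

**Ring B**

Step 1
Reactants: 1 5-methylhex-4-enal; 2 methyl vinyl ketone (but-3-en-2-one)
Product: 3 (2S)-2-(3-methylbut-2-en-1-yl)-5-oxohexanal
Conditions: (S)-2-[methoxy(diphenyl)methyl]pyrrolidine (5 mol%), ethyl 3,4-dihydroxybenzoate (20 mol%), neat, 4 °C
Reagents that add atoms: none
Why: Enamine-mediated organocatalytic Michael addition of an aldehyde to a vinyl ketone; the (S)-diarylprolinol ether forms the E-enamine of 1 and shields one face, so 2 should add to the open face and set C2 as S (the future C7).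

Step 2
Reactants: 3 (2S)-2-(3-methylbut-2-en-1-yl)-5-oxohexanal
Product: 4 (4S)-4-(3-methylbut-2-en-1-yl)cyclohex-2-en-1-one
Conditions: KOH (0.1 M aq.), Bu4NOH (cat.), THF–Et2O, 40 °C
Reagents that add atoms: none
Why: Intramolecular aldol condensation of the 1,5-ketoaldehyde; only the methyl-ketone enolate reaches the aldehyde through a six-membered ring, and the mild base should preserve the stereocentre, which becomes the γ-carbon of the enone.

Step 3
Reactants: 4 (4S)-4-(3-methylbut-2-en-1-yl)cyclohex-2-en-1-one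
Product: 5 trimethyl{[(3S,4S)-3-methyl-4-(3-methylbut-2-en-1-yl)cyclohex-1-en-1-yl]oxy}silane
Conditions: Me2CuLi, Me3SiCl, THF–Et2O, −78 °C; Et3N, pentane work-up
Reagents that add atoms: lithium dimethylcuprate, [Li+].C[Cu-]C; chlorotrimethylsilane, C[Si](C)(C)Cl
Why: Chlorosilane-accelerated Gilman cuprate 1,4-addition with the enolate trapped as the regiodefined silyl enol ether; methyl should enter anti to the C4 prenyl group, and this new centre is removed again in step 4.

Step 4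
Reactants: 5 trimethyl{[(3S,4S)-3-methyl-4-(3-methylbut-2-en-1-yl)cyclohex-1-en-1-yl]oxy}silane
Product: 6 (4S)-3-methyl-4-(3-methylbut-2-en-1-yl)cyclohex-2-en-1-one
Conditions: Pd(OAc)2 (1.1 equiv), MeCN, 23 °C
Reagents that add atoms: none
Why: Saegusa–Ito oxidation; the divalent-palladium enolate formed at C2 can β-hydride-eliminate only toward C3, giving the 3-methyl enone without touching the γ-stereocentre.

Step 5
Reactants: 6 (4S)-3-methyl-4-(3-methylbut-2-en-1-yl)cyclohex-2-en-1-one; 7 prenyl bromide (1-bromo-3-methylbut-2-ene)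
Product: 9 (2R,4S)-3,3-dimethyl-2,4-bis(3-methylbut-2-en-1-yl)cyclohexan-1-one, via lithium enolate 8 (not isolated)
Conditions: Me2CuLi, Et2O, 0 °C; then 7 (excess), HMPA–THF, −20 → 23 °C
Reagents that add atoms: lithium dimethylcuprate, [Li+].C[Cu-]C
Why: Tandem cuprate conjugate addition–enolate alkylation; the second methyl completes the gem-dimethyl carbon and the regiospecific enolate 8 is allylated at C2 by the reactive allylic bromide, the C2 configuration being erased in step 7.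

Step 6
Reactants: 9 (2R,4S)-3,3-dimethyl-2,4-bis(3-methylbut-2-en-1-yl)cyclohexan-1-one
Product: 11 tert-butyl{[(4R,6R)-5,5-dimethyl-4,6-bis(3-methylbut-2-en-1-yl)cyclohex-1-en-1-yl]oxy}dimethylsilane, via kinetic lithium enolate 10 (not isolated)
Conditions: LiN(iPr)2, THF, −78 °C; then tBuMe2SiOTf, −78 → 0 °C
Reagents that add atoms: tert-butyldimethylsilyl trifluoromethanesulfonate, CC(C)(C)[Si](C)(C)OS(=O)(=O)C(F)(F)F
Why: Kinetic enolisation removes the unhindered C6 proton rather than the C2 methine flanked by the quaternary carbon, and O-silylation gives the less substituted silyl enol ether that serves as the nucleophile in step 7.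

**Ring A (key step) and masking**

Step 7
Reactants: 11 tert-butyl{[(4R,6R)-5,5-dimethyl-4,6-bis(3-methylbut-2-en-1-yl)cyclohex-1-en-1-yl]oxy}dimethylsilane; 12 malonyl dichloride
Product: 14 (1R,5S,7R)-4-hydroxy-8,8-dimethyl-1,7-bis(3-methylbut-2-en-1-yl)bicyclo[3.3.1]non-3-ene-2,9-dione, via β-ketoacyl chloride 13 (not isolated)
Conditions: 12 (2 equiv), Et2O, −20 °C; then KOH (aq.), BnEt3NCl, 23 °C; aq. HCl
Reagents that add atoms: none
Why: Effenberger α,α′-annulation (formal [3+3]): one acyl chloride of 12 C-acylates the silyl enol ether at its unsubstituted α-carbon with loss of the silyl group to give 13, whose ketone re-enolises toward the prenyl-bearing α-carbon and is acylated intramolecularly by the second acyl chloride, the KOH/phase-transfer stage funnelling any O-acylated material to the C-acylated trione. The closest known reaction type is the malonyl dichloride annulation of 2-substituted cyclohexanone enol ethers to bicyclo[3.3.1]nonane-2,4,9-triones. Ring A closes by a 6-(enolendo)-exo-trig C-acylation, which can bridge the two α-carbons of ring B only in a cis-diaxial sense. C1 and C5 are therefore set as a pair, and their sense is controlled by the existing C7 centre: the bridge should form on the face of ring B that leaves the C7 prenyl group equatorial and exo (trans to C2–C4), because the alternative forces it axial beneath the forming ring. The step needs C- over O-acylation and ring closure over oligomerisation; low temperature, excess 12, the basic second stage and the fact that 13 can close a six-membered ring only through its C2 enol are expected to secure this. The labile C2 configuration carried in from 9 is lost, so the epimer composition of 11 does not matter.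

Step 8
Reactants: 14 (1R,5S,7R)-4-hydroxy-8,8-dimethyl-1,7-bis(3-methylbut-2-en-1-yl)bicyclo[3.3.1]non-3-ene-2,9-dione
Product: 15 (1R,5S,7R)-4-methoxy-8,8-dimethyl-1,7-bis(3-methylbut-2-en-1-yl)bicyclo[3.3.1]non-3-ene-2,9-dione
Conditions: Me2SO4, K2CO3, acetone, 56 °C
Reagents that add atoms: dimethyl sulfate, COS(=O)(=O)OC
Why: O-Alkylation of the vinylogous acid masks the 1,3-diketone as a vinylogous methyl ester, the oxygen on C4 (next to the CH bridgehead) being less hindered than that next to the quaternary C1.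

**C5 side chain**

Step 9
Reactants: 16 prenyl acetate (3-methylbut-2-en-1-yl acetate)
Product: 17 (2E)-3-methyl-4-oxobut-2-en-1-yl acetate
Conditions: SeO2 (1.1 equiv), wet 1,4-dioxane, 80 °C
Reagents that add atoms: selenium dioxide, O=[Se]=O
Why: Selenium dioxide allylic oxidation (ene reaction, then [2,3]-sigmatropic shift) is selective for the E-methyl group of a trisubstituted alkene and so fixes the E geometry of the future C2′=C3′ bond.

Step 10
Reactants: 17 (2E)-3-methyl-4-oxobut-2-en-1-yl acetate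
Product: 18 (2E,4S)-4-hydroxy-3-methylhepta-2,6-dien-1-yl acetate
Conditions: (S)-BINOL (10 mol%), Ti(OiPr)4 (10 mol%), 4 Å molecular sieves, CH2Cl2, −20 °C; allylSnBu3; aq. KF work-up
Reagents that add atoms: allyltributylstannane, C=CC[Sn](CCCC)(CCCC)CCCC
Why: Keck asymmetric allylation; the (S)-BINOL–titanium Lewis acid should direct allyl transfer to the Si face of the enal and give the 4S carbinol, the ester and the trisubstituted alkene being inert.

Step 11
Reactants: 18 (2E,4S)-4-hydroxy-3-methylhepta-2,6-dien-1-yl acetate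
Product: 19 (2E,4S)-4-[(tert-butyldimethylsilyl)oxy]-3-methylhepta-2,6-dien-1-yl acetate
Conditions: tBuMe2SiCl, imidazole, DMF, 23 °C
Reagents that add atoms: tert-butyldimethylsilyl chloride, CC(C)(C)[Si](C)(C)Cl
Why: Imidazole-promoted silylation of the secondary alcohol gives an ether that tolerates the amide bases of steps 15 and 18.

Step 12
Reactants: 19 (2E,4S)-4-[(tert-butyldimethylsilyl)oxy]-3-methylhepta-2,6-dien-1-yl acetate
Product: 20 (2E,4S)-4-[(tert-butyldimethylsilyl)oxy]-3,7-dimethylocta-2,6-dien-1-yl acetate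
Conditions: second-generation Grubbs catalyst (H2IMes)(PCy3)Cl2Ru=CHPh (5 mol%), 2-methylbut-2-ene (excess), CH2Cl2, 40 °C
Reagents that add atoms: 2-methylbut-2-ene, CC=C(C)C
Why: Olefin cross-metathesis; only the monosubstituted alkene engages the ruthenium carbene and is capped with an isopropylidene unit, the trisubstituted allylic alkene being unreactive.

Step 13
Reactants: 20 (2E,4S)-4-[(tert-butyldimethylsilyl)oxy]-3,7-dimethylocta-2,6-dien-1-yl acetate
Product: 21 (2E,4S)-4-[(tert-butyldimethylsilyl)oxy]-3,7-dimethylocta-2,6-dien-1-ol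
Conditions: K2CO3 (cat.), MeOH, 0 → 23 °C
Reagents that add atoms: none
Why: Base-catalysed methanolysis (transesterification) removes the acetate and leaves the silyl ether untouched.

Step 14
Reactants: 21 (2E,4S)-4-[(tert-butyldimethylsilyl)oxy]-3,7-dimethylocta-2,6-dien-1-ol
Product: 22 {[(2E,4S)-1-bromo-3,7-dimethylocta-2,6-dien-4-yl]oxy}(tert-butyl)dimethylsilane
Conditions: CBr4, PPh3, CH2Cl2, 0 °C
Reagents that add atoms: carbon tetrabromide, BrC(Br)(Br)Br
Why: Appel bromination; bromide displaces the primary oxyphosphonium by SN2 under neutral conditions, without allylic transposition or loss of alkene geometry.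

**Fragment union and endgame**

Step 15
Reactants: 15 (1R,5S,7R)-4-methoxy-8,8-dimethyl-1,7-bis(3-methylbut-2-en-1-yl)bicyclo[3.3.1]non-3-ene-2,9-dione; 22 {[(2E,4S)-1-bromo-3,7-dimethylocta-2,6-dien-4-yl]oxy}(tert-butyl)dimethylsilane
Product: 24 (1R,5S,7R)-5-{(2E,4S)-4-[(tert-butyldimethylsilyl)oxy]-3,7-dimethylocta-2,6-dien-1-yl}-4-methoxy-8,8-dimethyl-1,7-bis(3-methylbut-2-en-1-yl)bicyclo[3.3.1]non-3-ene-2,9-dione, via bridgehead organolithium 23 (not isolated)
Conditions: LiN(iPr)2, THF, −78 °C; then 22, −78 → −30 °C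
Reagents that add atoms: none
Why: Bridgehead lithiation–alkylation; the amide base removes the only bridgehead proton (C5–H, α to the C9 ketone) and the configurationally locked carbanion 23 is alkylated by SN2 at the primary allylic bromide with retention at C5.

Step 16
Reactants: 25 3,4-dihydroxybenzoic acid
Product: 26 tert-butyldimethylsilyl 3,4-bis[(tert-butyldimethylsilyl)oxy]benzoate
Conditions: tBuMe2SiCl (3.5 equiv), imidazole, DMF, 23 °C
Reagents that add atoms: tert-butyldimethylsilyl chloride, CC(C)(C)[Si](C)(C)Cl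
Why: Exhaustive silylation protects both phenols and turns the acid into a silyl ester that is activated directly in step 17.

Step 17
Reactants: 26 tert-butyldimethylsilyl 3,4-bis[(tert-butyldimethylsilyl)oxy]benzoate
Product: 27 3,4-bis[(tert-butyldimethylsilyl)oxy]benzoyl chloride
Conditions: (COCl)2, DMF (cat.), CH2Cl2, 0 → 23 °C
Reagents that add atoms: oxalyl chloride, ClC(=O)C(Cl)=O
Why: The Vilsmeier-type chloroiminium reagent converts the silyl ester directly into the acid chloride under neutral conditions that leave the aryl silyl ethers intact.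

Step 18
Reactants: 24 (1R,5S,7R)-5-{(2E,4S)-4-[(tert-butyldimethylsilyl)oxy]-3,7-dimethylocta-2,6-dien-1-yl}-4-methoxy-8,8-dimethyl-1,7-bis(3-methylbut-2-en-1-yl)bicyclo[3.3.1]non-3-ene-2,9-dione; 27 3,4-bis[(tert-butyldimethylsilyl)oxy]benzoyl chloride
Product: 29 (1S,5S,7R)-3-{3,4-bis[(tert-butyldimethylsilyl)oxy]benzoyl}-5-{(2E,4S)-4-[(tert-butyldimethylsilyl)oxy]-3,7-dimethylocta-2,6-dien-1-yl}-4-methoxy-8,8-dimethyl-1,7-bis(3-methylbut-2-en-1-yl)bicyclo[3.3.1]non-3-ene-2,9-dione, via C3 vinyllithium 28 (not isolated)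
Conditions: lithium 2,2,6,6-tetramethylpiperidide, THF, −78 °C; then 27, −78 → −40 °C
Reagents that add atoms: none
Why: Vinyl deprotonation–acylation; with both bridgeheads quaternary the hindered amide can remove only C3–H (between the C2 carbonyl and the methoxy-bearing C4), and vinyllithium 28 is C-acylated by the acid chloride.

Step 19
Reactants: 29 (1S,5S,7R)-3-{3,4-bis[(tert-butyldimethylsilyl)oxy]benzoyl}-5-{(2E,4S)-4-[(tert-butyldimethylsilyl)oxy]-3,7-dimethylocta-2,6-dien-1-yl}-4-methoxy-8,8-dimethyl-1,7-bis(3-methylbut-2-en-1-yl)bicyclo[3.3.1]non-3-ene-2,9-dione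
Product: 30 (1S,5S,7R)-3-(3,4-dihydroxybenzoyl)-5-[(2E,4S)-4-hydroxy-3,7-dimethylocta-2,6-dien-1-yl]-4-methoxy-8,8-dimethyl-1,7-bis(3-methylbut-2-en-1-yl)bicyclo[3.3.1]non-3-ene-2,9-dione
Conditions: Bu4NF, AcOH, THF, 0 → 23 °C
Reagents that add atoms: none
Why: Fluoride-mediated cleavage of the three Si–O bonds, buffered with acetic acid to spare the acylated vinylogous ester.

Step 20
Reactants: 30 (1S,5S,7R)-3-(3,4-dihydroxybenzoyl)-5-[(2E,4S)-4-hydroxy-3,7-dimethylocta-2,6-dien-1-yl]-4-methoxy-8,8-dimethyl-1,7-bis(3-methylbut-2-en-1-yl)bicyclo[3.3.1]non-3-ene-2,9-dione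
Product: 31 (1S,5S,7R)-3-(3,4-dihydroxybenzoyl)-4-hydroxy-5-[(2E,4S)-4-hydroxy-3,7-dimethylocta-2,6-dien-1-yl]-8,8-dimethyl-1,7-bis(3-methylbut-2-en-1-yl)bicyclo[3.3.1]non-3-ene-2,9-dione
Conditions: LiOH, H2O–1,4-dioxane (degassed), 90 °C; then cold aq. HCl to pH 3
Reagents that add atoms: lithium hydroxide, [Li+].[OH-]
Why: Hydrolysis of the vinylogous methyl ester by addition–elimination of hydroxide at C4 (activated by two carbonyl groups) releases the enolised β-triketone, and no stereocentre can epimerise because both bridgeheads are quaternary.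

**Compound list**

1 | 5-methylhex-4-enal | CC(C)=CCCC=O | starting material
2 | methyl vinyl ketone | CC(=O)C=C | starting material
3 | (2S)-2-(3-methylbut-2-en-1-yl)-5-oxohexanal | O=C[C@H](CC=C(C)C)CCC(C)=O | intermediate
4 | (4S)-4-(3-methylbut-2-en-1-yl)cyclohex-2-en-1-one | O=C1CC[C@@H](CC=C(C)C)C=C1 | intermediate
5 | trimethyl{[(3S,4S)-3-methyl-4-(3-methylbut-2-en-1-yl)cyclohex-1-en-1-yl]oxy}silane | C[Si](C)(C)OC1=C[C@@H](C)[C@H](CC=C(C)C)CC1 | intermediate
6 | (4S)-3-methyl-4-(3-methylbut-2-en-1-yl)cyclohex-2-en-1-one | O=C1CC[C@@H](CC=C(C)C)C(C)=C1 | intermediate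
7 | prenyl bromide (1-bromo-3-methylbut-2-ene) | CC(C)=CCBr | starting material
8 | lithium (4S)-3,3-dimethyl-4-(3-methylbut-2-en-1-yl)cyclohex-1-en-1-olate | [Li]OC1=CC(C)(C)[C@H](CC=C(C)C)CC1 | intermediate
9 | (2R,4S)-3,3-dimethyl-2,4-bis(3-methylbut-2-en-1-yl)cyclohexan-1-one | O=C1CC[C@@H](CC=C(C)C)C(C)(C)[C@H]1CC=C(C)C | intermediate
10 | lithium (4R,6R)-5,5-dimethyl-4,6-bis(3-methylbut-2-en-1-yl)cyclohex-1-en-1-olate | [Li]OC1=CC[C@@H](CC=C(C)C)C(C)(C)[C@H]1CC=C(C)C | intermediate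
11 | tert-butyl{[(4R,6R)-5,5-dimethyl-4,6-bis(3-methylbut-2-en-1-yl)cyclohex-1-en-1-yl]oxy}dimethylsilane | CC(C)(C)[Si](C)(C)OC1=CC[C@@H](CC=C(C)C)C(C)(C)[C@H]1CC=C(C)C | intermediate
12 | malonyl dichloride | ClC(=O)CC(Cl)=O | starting material
13 | 3-[(5R)-4,4-dimethyl-3,5-bis(3-methylbut-2-en-1-yl)-2-oxocyclohexyl]-3-oxopropanoyl chloride (ring C1 and C3 labile) | ClC(=O)CC(=O)C1C[C@@H](CC=C(C)C)C(C)(C)C(CC=C(C)C)C1=O | intermediate
14 | (1R,5S,7R)-4-hydroxy-8,8-dimethyl-1,7-bis(3-methylbut-2-en-1-yl)bicyclo[3.3.1]non-3-ene-2,9-dione | CC(C)=CC[C@@H]1C[C@@H]2C(=O)[C@@](CC=C(C)C)(C(=O)C=C2O)C1(C)C | intermediate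
15 | (1R,5S,7R)-4-methoxy-8,8-dimethyl-1,7-bis(3-methylbut-2-en-1-yl)bicyclo[3.3.1]non-3-ene-2,9-dione | CC(C)=CC[C@@H]1C[C@@H]2C(=O)[C@@](CC=C(C)C)(C(=O)C=C2OC)C1(C)C | intermediate
16 | prenyl acetate (3-methylbut-2-en-1-yl acetate) | CC(C)=CCOC(C)=O | starting material
17 | (2E)-3-methyl-4-oxobut-2-en-1-yl acetate | CC(=O)OC/C=C(\C)C=O | intermediate
18 | (2E,4S)-4-hydroxy-3-methylhepta-2,6-dien-1-yl acetate | CC(=O)OC/C=C(\C)[C@@H](O)CC=C | intermediate
19 | (2E,4S)-4-[(tert-butyldimethylsilyl)oxy]-3-methylhepta-2,6-dien-1-yl acetate | CC(=O)OC/C=C(\C)[C@@H](O[Si](C)(C)C(C)(C)C)CC=C | intermediate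
20 | (2E,4S)-4-[(tert-butyldimethylsilyl)oxy]-3,7-dimethylocta-2,6-dien-1-yl acetate | CC(=O)OC/C=C(\C)[C@@H](O[Si](C)(C)C(C)(C)C)CC=C(C)C | intermediate
21 | (2E,4S)-4-[(tert-butyldimethylsilyl)oxy]-3,7-dimethylocta-2,6-dien-1-ol | OC/C=C(\C)[C@@H](O[Si](C)(C)C(C)(C)C)CC=C(C)C | intermediate
22 | {[(2E,4S)-1-bromo-3,7-dimethylocta-2,6-dien-4-yl]oxy}(tert-butyl)dimethylsilane | BrC/C=C(\C)[C@@H](O[Si](C)(C)C(C)(C)C)CC=C(C)C | intermediate
23 | (1R,5S,7R)-5-lithio-4-methoxy-8,8-dimethyl-1,7-bis(3-methylbut-2-en-1-yl)bicyclo[3.3.1]non-3-ene-2,9-dione | CC(C)=CC[C@@H]1C[C@]2([Li])C(=O)[C@@](CC=C(C)C)(C(=O)C=C2OC)C1(C)C | intermediate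
24 | (1R,5S,7R)-5-{(2E,4S)-4-[(tert-butyldimethylsilyl)oxy]-3,7-dimethylocta-2,6-dien-1-yl}-4-methoxy-8,8-dimethyl-1,7-bis(3-methylbut-2-en-1-yl)bicyclo[3.3.1]non-3-ene-2,9-dione | CC(C)=CC[C@@H]1C[C@]2(C/C=C(\C)[C@@H](O[Si](C)(C)C(C)(C)C)CC=C(C)C)C(=O)[C@@](CC=C(C)C)(C(=O)C=C2OC)C1(C)C | intermediate
25 | 3,4-dihydroxybenzoic acid | OC(=O)c1ccc(O)c(O)c1 | starting material
26 | tert-butyldimethylsilyl 3,4-bis[(tert-butyldimethylsilyl)oxy]benzoate | CC(C)(C)[Si](C)(C)OC(=O)c1ccc(O[Si](C)(C)C(C)(C)C)c(O[Si](C)(C)C(C)(C)C)c1 | intermediate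
27 | 3,4-bis[(tert-butyldimethylsilyl)oxy]benzoyl chloride | ClC(=O)c1ccc(O[Si](C)(C)C(C)(C)C)c(O[Si](C)(C)C(C)(C)C)c1 | intermediate
28 | (1R,5S,7R)-5-{(2E,4S)-4-[(tert-butyldimethylsilyl)oxy]-3,7-dimethylocta-2,6-dien-1-yl}-3-lithio-4-methoxy-8,8-dimethyl-1,7-bis(3-methylbut-2-en-1-yl)bicyclo[3.3.1]non-3-ene-2,9-dione | CC(C)=CC[C@@H]1C[C@]2(C/C=C(\C)[C@@H](O[Si](C)(C)C(C)(C)C)CC=C(C)C)C(=O)[C@@](CC=C(C)C)(C(=O)C([Li])=C2OC)C1(C)C | intermediate
29 | (1S,5S,7R)-3-{3,4-bis[(tert-butyldimethylsilyl)oxy]benzoyl}-5-{(2E,4S)-4-[(tert-butyldimethylsilyl)oxy]-3,7-dimethylocta-2,6-dien-1-yl}-4-methoxy-8,8-dimethyl-1,7-bis(3-methylbut-2-en-1-yl)bicyclo[3.3.1]non-3-ene-2,9-dione | CC(C)=CC[C@@H]1C[C@]2(C/C=C(\C)[C@@H](O[Si](C)(C)C(C)(C)C)CC=C(C)C)C(=O)[C@@](CC=C(C)C)(C(=O)C(C(=O)c3ccc(O[Si](C)(C)C(C)(C)C)c(O[Si](C)(C)C(C)(C)C)c3)=C2OC)C1(C)C | intermediate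
30 | (1S,5S,7R)-3-(3,4-dihydroxybenzoyl)-5-[(2E,4S)-4-hydroxy-3,7-dimethylocta-2,6-dien-1-yl]-4-methoxy-8,8-dimethyl-1,7-bis(3-methylbut-2-en-1-yl)bicyclo[3.3.1]non-3-ene-2,9-dione | CC(C)=CC[C@@H]1C[C@]2(C/C=C(\C)[C@@H](O)CC=C(C)C)C(=O)[C@@](CC=C(C)C)(C(=O)C(C(=O)c3ccc(O)c(O)c3)=C2OC)C1(C)C | intermediate
31 | (1S,5S,7R)-3-(3,4-dihydroxybenzoyl)-4-hydroxy-5-[(2E,4S)-4-hydroxy-3,7-dimethylocta-2,6-dien-1-yl]-8,8-dimethyl-1,7-bis(3-methylbut-2-en-1-yl)bicyclo[3.3.1]non-3-ene-2,9-dione | CC(C)=CC[C@@H]1C[C@]2(C/C=C(\C)[C@@H](O)CC=C(C)C)C(=O)[C@@](CC=C(C)C)(C(=O)C(C(=O)c3ccc(O)c(O)c3)=C2O)C1(C)C | target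

**Step count and risks**

Total steps: 20. Longest linear sequence: 12 (steps 1–8, 15, 18, 19, 20).

Step 7 (annulation). The ring-closing acylation at the neopentyl, prenyl-bearing α-carbon may be outrun by O-acylation and by intermolecular oligomerisation of the acyl chloride intermediate. The fallback sets out from ketone 9 and comes back at 14. Ketone 9 is condensed with pyrrolidine (TiCl4, toluene) to the less substituted pyrrolidine enamine F1. α,α′-Annulation of the enamine with acryloyl chloride (MeCN, reflux, then aqueous hydrolysis), in which C-alkylation at the free α-carbon is followed by intramolecular C-acylation under neutral conditions, gives the bicyclic 2,9-dione F2. Dehydrogenation with IBX gives the bicyclic enone F3, and nucleophilic epoxidation (H2O2, NaOH) from the face of the C9 bridge gives the epoxy ketone F4. Isomerisation of this α,β-epoxy ketone catalysed by zerovalent palladium (Pd(PPh3)4, dppe, toluene, 80 °C) gives β-diketone 14.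

Step 5 (conjugate addition–prenylation). Proton transfer between product and enolate may cause enolate equilibration and over-alkylation, and SN2 next to the new quaternary carbon may be slow. The fallback sets out from enone 6 and comes back at 9. After the cuprate addition the enolate is O-acylated with allyl chloroformate to give the allyl enol carbonate F5. Pd(PPh3)4 (zerovalent palladium) then effects a decarboxylative Tsuji allylation that delivers the allyl group regiospecifically to C2 under neutral conditions, giving the 2-allyl ketone F6. Cross-metathesis with 2-methylbut-2-ene (second-generation Grubbs catalyst) converts allyl into prenyl and gives 9.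

Step 15 (bridgehead alkylation). The basic bridgehead carbanion may cause elimination or proton transfer with the γ-branched, silyloxy-bearing bromide, and deprotonation at C3 may compete. The fallback sets out from 15 and comes back at 24, building the chain on the core. The bridgehead anion is quenched with allyl bromide, a small and reactive electrophile, to give the 5-allyl compound F7. Cross-metathesis with methacrolein (second-generation Hoveyda–Grubbs catalyst (H2IMes)Cl2Ru=CH(C6H4-2-OiPr)) gives the E-enal F8. Keck allylation ((S)-BINOL, Ti(OiPr)4, allylSnBu3) gives the 4′S homoallylic alcohol F9, and cross-metathesis with 2-methylbut-2-ene gives the prenyl-terminated alcohol F10. Silylation (tBuMe2SiOTf, 2,6-lutidine) returns 24.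

**Further compounds**

F1 | step 7 | 1-[(4R,6R)-5,5-dimethyl-4,6-bis(3-methylbut-2-en-1-yl)cyclohex-1-en-1-yl]pyrrolidine | C1CCN(C1)C2=CC[C@@H](CC=C(C)C)C(C)(C)[C@H]2CC=C(C)C
F2 | step 7 | (1R,5R,7R)-8,8-dimethyl-1,7-bis(3-methylbut-2-en-1-yl)bicyclo[3.3.1]nonane-2,9-dione | CC(C)=CC[C@@H]1C[C@@H]2C(=O)[C@@](CC=C(C)C)(C(=O)CC2)C1(C)C
F3 | step 7 | (1R,5S,7R)-8,8-dimethyl-1,7-bis(3-methylbut-2-en-1-yl)bicyclo[3.3.1]non-3-ene-2,9-dione | CC(C)=CC[C@@H]1C[C@@H]2C(=O)[C@@](CC=C(C)C)(C(=O)C=C2)C1(C)C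
F4 | step 7 | 3,4-epoxide of F3 with the oxygen on the face of the C9 bridge (3,4-epoxy-8,8-dimethyl-1,7-bis(3-methylbut-2-en-1-yl)bicyclo[3.3.1]nonane-2,9-dione) | CC(C)=CC[C@@H]1C[C@@H]2C(=O)[C@@](CC=C(C)C)(C(=O)[C@H]3O[C@@H]23)C1(C)C
F5 | step 5 | (4S)-3,3-dimethyl-4-(3-methylbut-2-en-1-yl)cyclohex-1-en-1-yl prop-2-en-1-yl carbonate | C=CCOC(=O)OC1=CC(C)(C)[C@H](CC=C(C)C)CC1
F6 | step 5 | (2R,4S)-3,3-dimethyl-4-(3-methylbut-2-en-1-yl)-2-(prop-2-en-1-yl)cyclohexan-1-one | O=C1CC[C@@H](CC=C(C)C)C(C)(C)[C@H]1CC=C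
F7 | step 15 | (1R,5S,7R)-4-methoxy-8,8-dimethyl-1,7-bis(3-methylbut-2-en-1-yl)-5-(prop-2-en-1-yl)bicyclo[3.3.1]non-3-ene-2,9-dione | CC(C)=CC[C@@H]1C[C@]2(CC=C)C(=O)[C@@](CC=C(C)C)(C(=O)C=C2OC)C1(C)C
F8 | step 15 | (1R,5S,7R)-4-methoxy-8,8-dimethyl-5-[(2E)-3-methyl-4-oxobut-2-en-1-yl]-1,7-bis(3-methylbut-2-en-1-yl)bicyclo[3.3.1]non-3-ene-2,9-dione | CC(C)=CC[C@@H]1C[C@]2(C/C=C(\C)C=O)C(=O)[C@@](CC=C(C)C)(C(=O)C=C2OC)C1(C)C
F9 | step 15 | (1R,5S,7R)-5-[(2E,4S)-4-hydroxy-3-methylhepta-2,6-dien-1-yl]-4-methoxy-8,8-dimethyl-1,7-bis(3-methylbut-2-en-1-yl)bicyclo[3.3.1]non-3-ene-2,9-dione | CC(C)=CC[C@@H]1C[C@]2(C/C=C(\C)[C@@H](O)CC=C)C(=O)[C@@](CC=C(C)C)(C(=O)C=C2OC)C1(C)C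
F10 | step 15 | (1R,5S,7R)-5-[(2E,4S)-4-hydroxy-3,7-dimethylocta-2,6-dien-1-yl]-4-methoxy-8,8-dimethyl-1,7-bis(3-methylbut-2-en-1-yl)bicyclo[3.3.1]non-3-ene-2,9-dione | CC(C)=CC[C@@H]1C[C@]2(C/C=C(\C)[C@@H](O)CC=C(C)C)C(=O)[C@@](CC=C(C)C)(C(=O)C=C2OC)C1(C)C
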